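The route rests on unzipping rings A and B of the labdane at C4–C5 and C9–C10, which leads back to an all-E acyclic C20 chain. The feature exploited is that the trans-decalin (C4 gem-dimethyl, C10 methyl, equatorial C9 chain, C7=C8 alkene) is the chair–chair fold of three trisubstituted alkenes. The C13=C16 methylene next to acetoxy-bearing C14 is too electron-poor to join in. A single chiral-acid protonation at C3 thus closes both rings, sets C5, C9 and C10 and gives the target itself. Its precursor is the (14S)-tetraene diacetate, built from farnesol through geranylgeraniol, Sharpless epoxidation and a titanium-mediated epoxide-to-ene-diol isomerisation.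

Key step: step 9

Numbering: labdane numbers are used for the chain carbons in the acyclic compounds too. C15 is the CH2O terminus, C14 the carbinol carbon, C13=C16 the methylene unit and C3=C4 the terminal isopropylidene alkene.

Assumption: the catalyst antipode for step 9 is the one that converts (3E,7E)-homofarnesol into (−)-ambrox, whose decalin has the same absolute fold as the 5S,9S,10S target, and this sense of induction is taken to carry over to 13.

Step 1
Reactants: 1 (2E,6E)-farnesol
Product: 2 (2E,6E)-farnesyl bromide
Conditions: PBr3 (0.4 equiv), Et2O, −10 to 0 °C, dark; cold aq NaHCO3 wash; used crude the same day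
Reagents that add atoms: phosphorus tribromide, BrP(Br)Br
Why: Bromination of a primary allylic alcohol with PBr3 is an SN2 process at the unhindered CH2–O carbon, and at or below 0 °C in ether neither SN2′ transposition nor loss of the 2E geometry should compete.

Step 2
Reactants: 2 (2E,6E)-farnesyl bromide; 3 ethyl acetoacetate
Product: 5 ethyl (6E,10E)-7,11,15-trimethyl-3-oxohexadeca-6,10,14-trienoate, via acetoacetate dianion 4 (not isolated)
Conditions: 3 (1.1 equiv), NaH (1.15 equiv), THF, 0 °C; n-BuLi (1.1 equiv), 0 °C; 2 (1.0 equiv), 0 °C to rt; cold 1 M HCl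
Reagents that add atoms: none
Why: In this γ-alkylation of the acetoacetate dianion, the terminal carbanion of 4, formed last, is the more basic and nucleophilic site and displaces the primary allylic bromide by SN2, which forms the C11–C12 bond and leaves the three alkenes untouched.

Step 3
Reactants: 5 ethyl (6E,10E)-7,11,15-trimethyl-3-oxohexadeca-6,10,14-trienoate
Product: 7 ethyl (2Z,6E,10E)-3-[(diethoxyphosphoryl)oxy]-7,11,15-trimethylhexadeca-2,6,10,14-tetraenoate, via sodium enolate 6 (not isolated)
Conditions: NaH (1.1 equiv), Et2O, 0 °C; ClP(O)(OEt)2 (1.2 equiv), 0 °C to rt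
Reagents that add atoms: diethyl chlorophosphate, CCOP(=O)(Cl)OCC
Why: In this O-phosphorylation of a β-keto ester enolate, sodium in ether is chelated between the two oxygens of 6, which holds the enolate oxygen cis to the ester, and the hard chlorophosphate reacts at that oxygen to give the 2Z enol phosphate with the full farnesyl-derived chain intact.

Step 4
Reactants: 7 ethyl (2Z,6E,10E)-3-[(diethoxyphosphoryl)oxy]-7,11,15-trimethylhexadeca-2,6,10,14-tetraenoate
Product: 8 ethyl (2E,6E,10E)-geranylgeranoate (ethyl 3,7,11,15-tetramethylhexadeca-2,6,10,14-tetraenoate)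
Conditions: CuI (2.0 equiv), MeLi (4.0 equiv), Et2O, 0 °C; then 7, −78 to −45 °C; aq NH4Cl/NH3
Reagents that add atoms: lithium dimethylcuprate, [Li+].C[Cu-]C (made in the flask from methyllithium, [Li]C, and CuI)
Why: Addition–elimination of a Gilman cuprate on a β-phosphoryloxy enoate proceeds with retention of alkene geometry at low temperature, so methyl takes the place of the phosphate cis to the ester and the long chain ends up trans to it (2E).

Step 5
Reactants: 8 ethyl (2E,6E,10E)-geranylgeranoate
Product: 9 (2E,6E,10E)-geranylgeraniol
Conditions: i-Bu2AlH (2.3 equiv), CH2Cl2, −78 to 0 °C; aq potassium sodium tartrate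
Reagents that add atoms: none
Why: 1,2-Reduction of an α,β-unsaturated ester with i-Bu2AlH gives the allylic alcohol without conjugate reduction and without change of any alkene geometry.

Step 6
Reactants: 9 (2E,6E,10E)-geranylgeraniol
Product: 10 (2R,3R)-2,3-epoxygeranylgeraniol, [(2R,3R)-3-methyl-3-[(3E,7E)-4,8,12-trimethyltrideca-3,7,11-trien-1-yl]oxiran-2-yl]methanol
Conditions: Ti(OiPr)4 (5 mol %), D-(−)-diethyl tartrate (6 mol %), t-BuOOH (1.5 equiv, decane), 4 Å molecular sieves, CH2Cl2, −20 °C; aq NaOH/brine, 0 °C
Reagents that add atoms: tert-butyl hydroperoxide, CC(C)(C)OO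
Why: In the Katsuki–Sharpless asymmetric epoxidation only the alkene whose allylic hydroxyl binds titanium is oxidised, the D-(−)-tartrate ligand delivers oxygen to the face that gives the 2R,3R epoxide and so fixes the future C14 (C2 of 10), and catalytic titanium, sieves and −20 °C hold back premature epoxide opening.

Step 7
Reactants: 10 (2R,3R)-2,3-epoxygeranylgeraniol
Product: 12 (2S,6E,10E)-7,11,15-trimethyl-3-methylidenehexadeca-6,10,14-triene-1,2-diol, via titanium alkoxide 11 (not isolated)
Conditions: Ti(OiPr)4 (1.5 equiv), CH2Cl2, 23 °C; 10 % aq tartaric acid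
Reagents that add atoms: none
Why: This hydroxyl-directed Lewis acid isomerisation of a 2,3-epoxy alcohol to an ene-diol is known for 2,3-epoxygeraniol; in 11 the tethered titanium weakens the tertiary C13–O bond and one of its alkoxide ligands removes a proton from the C16 methyl, the group cis to the CH2O–Ti arm, so the C13=C16 methylene forms, the C14–O bond is never broken, and the descriptor changes from R to S only because the CIP ranking of C13 and C15 is reversed.

Step 8
Reactants: 12 (2S,6E,10E)-7,11,15-trimethyl-3-methylidenehexadeca-6,10,14-triene-1,2-diol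
Product: 13 (2S,6E,10E)-7,11,15-trimethyl-3-methylidenehexadeca-6,10,14-triene-1,2-diyl diacetate
Conditions: Ac2O (3 equiv), pyridine, 4-(dimethylamino)pyridine (5 mol %), CH2Cl2, 0 °C to rt; dilute citric acid wash, silica filtration, azeotropic drying
Reagents that add atoms: acetic anhydride, CC(=O)OC(C)=O
Why: Nucleophile-catalysed acylation of the primary and the secondary allylic hydroxyl under basic, non-ionising conditions leaves C14 and all four alkenes unchanged, and the acid wash removes amine traces that would quench the acid catalyst of the next step.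

Step 9
Reactants: 13 (2S,6E,10E)-7,11,15-trimethyl-3-methylidenehexadeca-6,10,14-triene-1,2-diyl diacetate
Product: 15 (5S,9S,10S,14S)-labda-7,13(16)-diene-14,15-diyl diacetate (CNP0289003.1), via labdenyl C8 cation 14 (not isolated)
Conditions: confined imidodiphosphorimidate Brønsted acid (IDPi: two 3,3′-diaryl-1,1′-bi-2-naphthol phosphorus units bridged by nitrogen, each phosphorus carrying an N-perfluoroarylsulfonyl imide group, aryl = spirocyclohexyl-fluoren-2-yl; 5 mol %), (CF3)3COH, 0 °C; Et3N quench; chromatography on AgNO3-impregnated silica
Reagents that add atoms: none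
Why: Proposed new method: The acid, held in its chiral pocket, protonates C3 of the terminal isopropylidene of 13, C5 of the C5=C10 alkene adds to C4 and C9 of the C8=C9 alkene adds to C10 in an antiperiplanar cascade that ends at the tertiary cation 14, and the imidodiphosphorimidate anion then takes the axial C7 hydrogen, which forms the C7=C8 alkene and returns the proton to the catalyst. The closest known reaction types are the imidodiphosphorimidate-catalysed cyclization of (3E,7E)-homofarnesol to (−)-ambrox in fluorinated alcohols, the BINOL–SnCl4 proton-initiated polyene cyclizations and the FSO3H bicyclization of farnesyl acetate to racemic drim-7-en-11-yl acetate; new here is the union of catalyst control with termination by regioselective proton loss on a tetraene that carries two esters. Ring A closes in a 6-endo-trig mode through a chair by the C4–C5 bond and ring B closes in a 6-endo-trig mode through a second chair by the C9–C10 bond. The E geometry of the C5=C10 and C8=C9 alkenes and anti addition across each of them fix C5, C10 and C9 relative to one another (trans ring fusion, equatorial C9 chain), the catalyst antipode fixes their absolute sense by choosing which face of the pre-folded chain is protonated, and C14 is a spectator whose presence turns any wrong-sense product into a separable diastereomer. Needed are initiation at C3=C4 only, a stop after two rings and loss of H7 in preference to H9 or H17: the terminal alkene is the most exposed basic site, the C13=C16 alkene is only 1,1-disubstituted and is drained by the two acetoxy groups, all the more once these are hydrogen-bonded to the fluorinated alcohol, the ester oxygens could reach C8 only through nine- or ten-membered rings, H9 is buried between C10 and the side chain, and an exocyclic C8=C17 alkene would be re-protonated and fed back to 14. A metal-free acid is chosen because the two acetates would tie up SnCl4, and the run is quenched with Et3N at full conversion so that the product is not drawn on to the tetrasubstituted C8=C9 isomer.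

Compound list
1 | (2E,6E)-farnesol | CC(C)=CCC/C(C)=C/CC/C(C)=C/CO | starting material
2 | (2E,6E)-farnesyl bromide | CC(C)=CCC/C(C)=C/CC/C(C)=C/CBr | intermediate
3 | ethyl acetoacetate | CCOC(=O)CC(C)=O | starting material
4 | sodium lithium dianion of ethyl acetoacetate | [Li+].[Na+].C=C([O-])C=C([O-])OCC | intermediate (not isolated)
5 | ethyl (6E,10E)-7,11,15-trimethyl-3-oxohexadeca-6,10,14-trienoate | CC(C)=CCC/C(C)=C/CC/C(C)=C/CCC(=O)CC(=O)OCC | intermediate
6 | chelated sodium (Z)-enolate of 5 | CC(C)=CCC/C(C)=C/CC/C(C)=C/CC/C([O-])=C/C(=O)OCC.[Na+] | intermediate (not isolated)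
7 | ethyl (2Z,6E,10E)-3-[(diethoxyphosphoryl)oxy]-7,11,15-trimethylhexadeca-2,6,10,14-tetraenoate | CC(C)=CCC/C(C)=C/CC/C(C)=C/CC/C(OP(=O)(OCC)OCC)=C/C(=O)OCC | intermediate
8 | ethyl (2E,6E,10E)-geranylgeranoate | CC(C)=CCC/C(C)=C/CC/C(C)=C/CC/C(C)=C/C(=O)OCC | intermediate
9 | (2E,6E,10E)-geranylgeraniol | CC(C)=CCC/C(C)=C/CC/C(C)=C/CC/C(C)=C/CO | intermediate
10 | (2R,3R)-2,3-epoxygeranylgeraniol | CC(C)=CCC/C(C)=C/CC/C(C)=C/CC[C@@]1(C)O[C@@H]1CO | intermediate
11 | triisopropoxytitanium alkoxide of 10 | CC(C)=CCC/C(C)=C/CC/C(C)=C/CC[C@@]1(C)O[C@@H]1CO[Ti](OC(C)C)(OC(C)C)OC(C)C | intermediate (not isolated)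
12 | (2S,6E,10E)-7,11,15-trimethyl-3-methylidenehexadeca-6,10,14-triene-1,2-diol | CC(C)=CCC/C(C)=C/CC/C(C)=C/CCC(=C)[C@@H](CO)O | intermediate
13 | (2S,6E,10E)-7,11,15-trimethyl-3-methylidenehexadeca-6,10,14-triene-1,2-diyl diacetate | CC(C)=CCC/C(C)=C/CC/C(C)=C/CCC(=C)[C@@H](COC(C)=O)OC(C)=O | intermediate
14 | 14,15-diacetoxylabd-13(16)-en-8-yl cation, ring centres and C14 as in 15, paired with the catalyst anion | C=C(CC[C@H]1[C+](C)CC[C@H]2C(C)(C)CCC[C@]12C)[C@@H](COC(C)=O)OC(C)=O | intermediate (not isolated)
15 | (5S,9S,10S,14S)-labda-7,13(16)-diene-14,15-diyl diacetate, i.e. (2S)-3-methylidene-5-[(1S,4aS,8aS)-2,5,5,8a-tetramethyl-1,4,4a,5,6,7,8,8a-octahydronaphthalen-1-yl]pentane-1,2-diyl diacetate | C=C(CC[C@H]1C(C)=CC[C@H]2C(C)(C)CCC[C@]12C)[C@@H](COC(C)=O)OC(C)=O | target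

Total step count: 9. Longest linear sequence: 9 steps (1 to 15).

Steps most likely to fail

Step 9 (the labelled step). Four things may go wrong:
- weak discrimination between the two folding senses at the initiating protonation
- carry-over of the cascade into the C13=C16 alkene
- unselective proton loss from the C8 cationic centre
- acid-induced ionisation at the allylic C14–O bond

The fallback uses known chemistry and runs from 13 back to 15. Catalyst control is given up and the C14 centre set in step 6 serves as an internal resolving handle. Compound 13 is treated with FSO3H (about 5 equiv) in 2-nitropropane at −78 °C and quenched cold with Et3N. This is the established superacid cyclization of open-chain terpenyl acetates. It delivers trans-fused bicyclic 7-enes, and a protonated ester switches off the alkene next to it. Both folding senses should then be populated, so 15 is expected together with (5R,9R,10R,14S)-labda-7,13(16)-diene-14,15-diyl diacetate F1. The two are diastereomers, not mirror images, and would be parted on AgNO3-impregnated silica or by preparative HPLC, at the cost of the material that folds the other way.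

Step 7. Three things may go wrong:
- proton loss from the C12 methylene in place of the C16 methyl
- addition of isopropoxide at C13
- stalling on the titanium chelate

The fallback runs from 2 back to 12. The C13–C16 unit is no longer derived from an epoxide. C14 is taken from the chiral pool and the methylene is installed by olefination, which leaves no regiochemical choice. Commercial methyl (R)-2,2-dimethyl-1,3-dioxolane-4-carboxylate (COC(=O)[C@H]1COC(C)(C)O1) is converted with MeNHOMe·HCl and i-PrMgCl (THF, −20 °C) into (4R)-N-methoxy-N,2,2-trimethyl-1,3-dioxolane-4-carboxamide F2. MeMgBr (THF, 0 °C) then gives (R)-1-(2,2-dimethyl-1,3-dioxolan-4-yl)ethanone F3. Its kinetic lithium enolate (LiN(iPr)2, THF–DMPU, −78 °C, deprotonation at CH3) is alkylated with bromide 2 to give (4E,8E)-1-[(4R)-2,2-dimethyl-1,3-dioxolan-4-yl]-5,9,13-trimethyltetradeca-4,8,12-trien-1-one F4. Wittig methylenation (Ph3PCH3Br, KN(SiMe3)2, THF, −78 to 0 °C) gives (4S)-2,2-dimethyl-4-[(5E,9E)-6,10,14-trimethylpentadeca-1,5,9,13-tetraen-2-yl]-1,3-dioxolane F5. Aqueous acetic acid at rt removes the acetonide to give 12. The dioxolane carbon keeps its four bonds throughout. Its descriptor goes from R (F2 to F4) to S (F5, 12) through the CIP ranking only.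

Step 4. Two things may go wrong: erosion of the stereochemical relay by bond rotation in the copper enolate if the mixture warms, or a second conjugate addition of methyl. The fallback runs from 5 back to 8 and bypasses the enol phosphate. Compound 5 is saponified and decarboxylated (KOH, aq EtOH; then dilute acid, gentle warming) to (5E,9E)-6,10,14-trimethylpentadeca-5,9,13-trien-2-one F6. A Horner–Wadsworth–Emmons reaction with triethyl phosphonoacetate (NaH, THF, 0 °C to rt) should give 8 as the main isomer beside ethyl (2Z,6E,10E)-geranylgeranoate F7, which is removed by chromatography. Geranylgeraniol 9 is also a catalogue compound, so steps 1 to 5 can be replaced by purchase if supply of 8 becomes limiting.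

Further compounds
F1 | step 9 | (5R,9R,10R,14S)-labda-7,13(16)-diene-14,15-diyl diacetate | C=C(CC[C@@H]1C(C)=CC[C@@H]2C(C)(C)CCC[C@@]12C)[C@@H](COC(C)=O)OC(C)=O
F2 | step 7 | (4R)-N-methoxy-N,2,2-trimethyl-1,3-dioxolane-4-carboxamide | CON(C)C(=O)[C@H]1COC(C)(C)O1
F3 | step 7 | (R)-1-(2,2-dimethyl-1,3-dioxolan-4-yl)ethanone | CC(=O)[C@H]1COC(C)(C)O1
F4 | step 7 | (4E,8E)-1-[(4R)-2,2-dimethyl-1,3-dioxolan-4-yl]-5,9,13-trimethyltetradeca-4,8,12-trien-1-one | CC(C)=CCC/C(C)=C/CC/C(C)=C/CCC(=O)[C@H]1COC(C)(C)O1
F5 | step 7 | (4S)-2,2-dimethyl-4-[(5E,9E)-6,10,14-trimethylpentadeca-1,5,9,13-tetraen-2-yl]-1,3-dioxolane | CC(C)=CCC/C(C)=C/CC/C(C)=C/CCC(=C)[C@H]1COC(C)(C)O1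
F6 | step 4 | (5E,9E)-6,10,14-trimethylpentadeca-5,9,13-trien-2-one | CC(C)=CCC/C(C)=C/CC/C(C)=C/CCC(C)=O
F7 | step 4 | ethyl (2Z,6E,10E)-geranylgeranoate | CC(C)=CCC/C(C)=C/CC/C(C)=C/CC/C(C)=C\C(=O)OCC
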